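## Retrosynthetic overview
1. The C3=C4 alkene and the free phenol are unveiled last, by dehydration of the C4 carbinol 23 and then desilylation. The light- and acid-sensitive chiral 2H-chromene therefore exists only in the last two steps.
2. Side chain: the C2'–C3' bond comes from an sp3–sp2 Negishi coupling of chromanylethylzinc 21 with the C13 (E)-alkenyl iodide 20, which is built from geraniol and a propyne unit.
3. Core (key step): the C3–C4 bond comes from an intermolecular amine-catalysed vinylogous aldol addition of prenal 5 to salicylaldehyde 4. Oxa-Michael closure (O1–C2, sets the stereocentre) and lactol formation follow in the same pot.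
4. Ring order: the benzene ring is bought (methylhydroquinone). The pyran ring forms in step 3. The temporary lactol bridge forms in step 3 and is opened in step 4.

Numbering: chroman numbering (O1, C2, C3, C4, C4a to C8a) is used for the core and primed numbers (C1' to C13') for the side chain. The target is (2S).

Assumption: the (R)-diarylprolinol silyl ether is taken to follow the sense reported for prenal with related salicylaldehydes (2R,4R lactol). If lactol 8 proves antipodal, the (S)-catalyst is used and nothing else changes. The anomeric centre of 8 is an inconsequential mixture.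

## Route

Step 1
Reactants: 1 2-methylhydroquinone
Product: 2 2-methyl-4-(triisopropylsilyloxy)phenol
Conditions: TIPSCl (1.0 equiv), imidazole, DMF, 0 °C → rt
Reagents that add atoms: triisopropylsilyl chloride, CC(C)[Si](Cl)(C(C)C)C(C)C
Why: Silyl ether formation, in which the bulky silyl chloride reacts much faster at the unhindered hydroxyl than at the one flanked by the methyl group, and the minor isomer and bis-ether are removed by chromatography.

Step 2
Reactants: 2 2-methyl-4-(triisopropylsilyloxy)phenol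
Product: 4 2-hydroxy-3-methyl-5-(triisopropylsilyloxy)benzaldehyde, via salicyl alcohol 3 (not isolated)
Conditions: MgCl2, Et3N, (CH2O)n, MeCN, reflux; then cold 1 M HCl
Reagents that add atoms: paraformaldehyde (as formaldehyde), C=O
Why: Casnati–Skattebøl ortho-formylation, in which the magnesium phenoxide delivers formaldehyde only to the single free ortho position and a second formaldehyde oxidises the benzylic alkoxide by hydride transfer.

Step 3 (key step)
Reactants: 4 2-hydroxy-3-methyl-5-(triisopropylsilyloxy)benzaldehyde; 5 3-methylbut-2-enal (prenal)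
Product: 8 bridged tricyclic lactol (cyclic hemiacetal of 7; 2R,4R in chroman numbering; anomer mixture), via hydroxy-enal 6 (not isolated), via chromanylacetaldehyde 7 (not isolated)
Conditions: 5 (3 equiv), (R)-2-{bis[3,5-bis(trifluoromethyl)phenyl](trimethylsilyloxy)methyl}pyrrolidine (30 mol %), PhCO2H (20 mol %), toluene, rt, 72 h
Reagents that add atoms: none
Why: Domino vinylogous aldol/oxa-Michael reaction, in which the γ-carbon of the prenal dienamine adds to the aldehyde of 4 (C3–C4 bond), the phenol then adds to the β-carbon of the E-iminium ion (this sets C2), and, because both additions are reversible and only the isomer with the C4 oxygen cis to the acetaldehyde arm can close to the lactol, one diastereomer accumulates.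

Step 4
Reactants: 8 bridged tricyclic lactol
Product: 9 (2S,4R)-2-(2-hydroxyethyl)-2,8-dimethyl-6-(triisopropylsilyloxy)chroman-4-ol
Conditions: NaBH4, MeOH, 0 °C
Reagents that add atoms: none
Why: Hydride reduction of the open hydroxy-aldehyde tautomer touches no stereocentre, and removing the carbonyl group closes the retro-oxa-Michael path, so C2 is fixed from here on (the descriptor changes from R to S by priority only).

Step 5
Reactants: 9 (2S,4R)-2-(2-hydroxyethyl)-2,8-dimethyl-6-(triisopropylsilyloxy)chroman-4-ol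
Product: 10 2-[(2S,4R)-4-hydroxy-2,8-dimethyl-6-(triisopropylsilyloxy)chroman-2-yl]ethyl 4-methylbenzenesulfonate
Conditions: TsCl (1.1 equiv), Et3N, DMAP (cat.), CH2Cl2, 0 °C
Reagents that add atoms: 4-toluenesulfonyl chloride, Cc1ccc(cc1)S(=O)(=O)Cl
Why: Chemoselective sulfonylation, in which the primary alcohol is tosylated far faster than the hindered secondary benzylic alcohol and the low temperature suppresses intramolecular ether formation.

Step 6
Reactants: 10 primary tosylate
Product: 11 2-[(2S,4R)-4-(tert-butyldimethylsilyloxy)-2,8-dimethyl-6-(triisopropylsilyloxy)chroman-2-yl]ethyl 4-methylbenzenesulfonate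
Conditions: TBSOTf, 2,6-lutidine, CH2Cl2, −78 → 0 °C
Reagents that add atoms: tert-butyldimethylsilyl triflate, CC(C)(C)[Si](C)(C)OS(=O)(=O)C(F)(F)F
Why: Silyl ether protection under non-nucleophilic basic conditions masks the C4 carbinol, which keeps C3–C4 saturated (no allylic aryl ether) during the metal-mediated steps.

Step 7
Reactants: 11 silylated tosylate
Product: 12 (2R,4R)-4-(tert-butyldimethylsilyloxy)-2-(2-iodoethyl)-2,8-dimethyl-6-(triisopropylsilyloxy)chroman
Conditions: NaI, acetone, reflux
Reagents that add atoms: sodium iodide, [Na+].[I-]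
Why: Finkelstein SN2 displacement at an unhindered primary carbon is driven by precipitation of the sulfonate salt, and the change of the C2 descriptor to R is a priority effect of iodine only.

Step 8
Reactants: 13 geraniol
Product: 14 geranyl bromide ((2E)-1-bromo-3,7-dimethylocta-2,6-diene)
Conditions: PBr3 (0.4 equiv), Et2O, −10 °C
Reagents that add atoms: phosphorus tribromide, BrP(Br)Br
Why: Bromination of the allylic alcohol through its phosphite ester proceeds at low temperature without allylic transposition or E/Z leakage, and the bromide is used fresh.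

Step 9
Reactants: 14 geranyl bromide; 15 1-(trimethylsilyl)propyne
Product: 17 trimethyl[(5E)-6,10-dimethylundeca-5,9-dien-1-yn-1-yl]silane, via lithiated silylpropyne 16 (not isolated)
Conditions: 15, n-BuLi, THF, −78 → −20 °C; then 14, −78 °C → rt
Reagents that add atoms: none
Why: Propargylic lithiation followed by SN2 alkylation of the primary allylic bromide, in which the silyl group blocks the alkyne terminus and steers reaction to the propargylic carbon.

Step 10
Reactants: 17 silylalkyne
Product: 18 (5E)-6,10-dimethylundeca-5,9-dien-1-yne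
Conditions: K2CO3, MeOH, rt
Reagents that add atoms: none
Why: Base-catalysed protodesilylation of the alkynylsilane leaves the trisubstituted alkenes untouched.

Step 11
Reactants: 18 (5E)-6,10-dimethylundeca-5,9-dien-1-yne
Product: 20 (1E,5E)-1-iodo-2,6,10-trimethylundeca-1,5,9-triene, via alkenylalane 19 (not isolated)
Conditions: Me3Al, Cp2ZrCl2 (25 mol %), CH2Cl2, 0 °C → rt; then I2, THF, −30 → 0 °C
Reagents that add atoms: trimethylaluminium, C[Al](C)C; iodine, [I][I]
Why: Negishi zirconium-catalysed carboalumination adds methyl and aluminium syn across the terminal alkyne only, and iodinolysis with retention gives the E-alkenyl iodide.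

Step 12
Reactants: 12 primary iodide; 20 (E)-alkenyl iodide
Product: 22 (2S,4R)-4-(tert-butyldimethylsilyloxy)-2,8-dimethyl-6-(triisopropylsilyloxy)-2-[(3E,7E)-4,8,12-trimethyltrideca-3,7,11-trien-1-yl]chroman, via alkylzinc iodide 21 (not isolated)
Conditions: Zn dust (activated by BrCH2CH2Br and Me3SiCl), THF, 40 °C; then 20, PdCl2(dppf) (3 mol %), THF, rt → 40 °C
Reagents that add atoms: none
Why: Zinc insertion into the primary C–I bond followed by Negishi cross-coupling, in which zerovalent palladium adds to the alkenyl iodide with retention so the 3'E geometry is carried over, and the dppf ligand suppresses β-hydride elimination.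

Step 13
Reactants: 22 bis-silyl ether
Product: 23 (2S,4R)-2,8-dimethyl-6-(triisopropylsilyloxy)-2-[(3E,7E)-4,8,12-trimethyltrideca-3,7,11-trien-1-yl]chroman-4-ol
Conditions: HF·pyridine, pyridine, THF, 0 °C → rt
Reagents that add atoms: none
Why: Selective desilylation, in which buffered acidic fluoride cleaves the alkyl TBS ether much faster than the bulkier aryl TIPS ether and is mild enough for the triene.

Step 14
Reactants: 23 C4 carbinol
Product: 25 triisopropyl({(2S)-2,8-dimethyl-2-[(3E,7E)-4,8,12-trimethyltrideca-3,7,11-trien-1-yl]-2H-chromen-6-yl}oxy)silane, via C4 mesylate 24 (not isolated)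
Conditions: MsCl, Et3N, CH2Cl2, −20 → 0 °C; then DBU, rt, dark
Reagents that add atoms: none
Why: Mesylation and base-induced β-elimination of the activated benzylic sulfonate gives the conjugated C3=C4 alkene under acid-free conditions, so neither the triene nor the C2–O bond is ionised, and only the auxiliary C4 stereocentre is lost.

Step 15
Reactants: 25 silyl-protected chromene
Product: 26 (2S)-2,8-dimethyl-2-[(3E,7E)-4,8,12-trimethyltrideca-3,7,11-trien-1-yl]-2H-chromen-6-ol (target)
Conditions: TBAF, AcOH (1:1), THF, 0 °C, dark, under argon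
Reagents that add atoms: none
Why: Fluoride-induced cleavage of the aryl silyl ether is fast at 0 °C, the acetic acid buffer avoids an oxidisable free phenoxide, and exclusion of light prevents racemisation by electrocyclic ring opening.

## Compound list
1 | 2-methylhydroquinone | Cc1cc(O)ccc1O | starting material
2 | 2-methyl-4-(triisopropylsilyloxy)phenol | Cc1cc(O[Si](C(C)C)(C(C)C)C(C)C)ccc1O | intermediate
3 | 2-(hydroxymethyl)-6-methyl-4-(triisopropylsilyloxy)phenol (in the flask as its magnesium salt) | OCc1cc(O[Si](C(C)C)(C(C)C)C(C)C)cc(C)c1O | intermediate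
4 | 2-hydroxy-3-methyl-5-(triisopropylsilyloxy)benzaldehyde | O=Cc1cc(O[Si](C(C)C)(C(C)C)C(C)C)cc(C)c1O | intermediate
5 | 3-methylbut-2-enal (prenal) | CC(C)=CC=O | starting material
6 | (2E,5R)-5-hydroxy-5-[2-hydroxy-3-methyl-5-(triisopropylsilyloxy)phenyl]-3-methylpent-2-enal (in the flask as its iminium ion) | O=C/C=C(\C)C[C@@H](O)c1cc(O[Si](C(C)C)(C(C)C)C(C)C)cc(C)c1O | intermediate
7 | 2-[(2R,4R)-4-hydroxy-2,8-dimethyl-6-(triisopropylsilyloxy)chroman-2-yl]acetaldehyde | O=CC[C@@]1(C)C[C@@H](O)c2cc(O[Si](C(C)C)(C(C)C)C(C)C)cc(C)c2O1 | intermediate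
8 | bridged tricyclic lactol, the cyclic hemiacetal of 7 between the C4 oxygen and the aldehyde (2,6-methano-1,5-benzodioxocin-4-ol skeleton), anomer mixture | OC1C[C@@]2(C)C[C@@H](O1)c3cc(O[Si](C(C)C)(C(C)C)C(C)C)cc(C)c3O2 | intermediate
9 | (2S,4R)-2-(2-hydroxyethyl)-2,8-dimethyl-6-(triisopropylsilyloxy)chroman-4-ol | OCC[C@@]1(C)C[C@@H](O)c2cc(O[Si](C(C)C)(C(C)C)C(C)C)cc(C)c2O1 | intermediate
10 | 2-[(2S,4R)-4-hydroxy-2,8-dimethyl-6-(triisopropylsilyloxy)chroman-2-yl]ethyl 4-methylbenzenesulfonate | Cc1ccc(cc1)S(=O)(=O)OCC[C@@]1(C)C[C@@H](O)c2cc(O[Si](C(C)C)(C(C)C)C(C)C)cc(C)c2O1 | intermediate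
11 | 2-[(2S,4R)-4-(tert-butyldimethylsilyloxy)-2,8-dimethyl-6-(triisopropylsilyloxy)chroman-2-yl]ethyl 4-methylbenzenesulfonate | Cc1ccc(cc1)S(=O)(=O)OCC[C@@]1(C)C[C@@H](O[Si](C)(C)C(C)(C)C)c2cc(O[Si](C(C)C)(C(C)C)C(C)C)cc(C)c2O1 | intermediate
12 | (2R,4R)-4-(tert-butyldimethylsilyloxy)-2-(2-iodoethyl)-2,8-dimethyl-6-(triisopropylsilyloxy)chroman | ICC[C@@]1(C)C[C@@H](O[Si](C)(C)C(C)(C)C)c2cc(O[Si](C(C)C)(C(C)C)C(C)C)cc(C)c2O1 | intermediate
13 | geraniol | CC(C)=CCC/C(C)=C/CO | starting material
14 | geranyl bromide | CC(C)=CCC/C(C)=C/CBr | intermediate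
15 | 1-(trimethylsilyl)propyne | CC#C[Si](C)(C)C | starting material
16 | [3-(trimethylsilyl)prop-2-yn-1-yl]lithium | [Li]CC#C[Si](C)(C)C | intermediate
17 | trimethyl[(5E)-6,10-dimethylundeca-5,9-dien-1-yn-1-yl]silane | CC(C)=CCC/C(C)=C/CCC#C[Si](C)(C)C | intermediate
18 | (5E)-6,10-dimethylundeca-5,9-dien-1-yne | CC(C)=CCC/C(C)=C/CCC#C | intermediate
19 | dimethyl[(1E,5E)-2,6,10-trimethylundeca-1,5,9-trien-1-yl]alane | CC(C)=CCC/C(C)=C/CC/C(C)=C/[Al](C)C | intermediate
20 | (1E,5E)-1-iodo-2,6,10-trimethylundeca-1,5,9-triene | CC(C)=CCC/C(C)=C/CC/C(C)=C/I | intermediate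
21 | {2-[(2R,4R)-4-(tert-butyldimethylsilyloxy)-2,8-dimethyl-6-(triisopropylsilyloxy)chroman-2-yl]ethyl}zinc iodide | I[Zn]CC[C@@]1(C)C[C@@H](O[Si](C)(C)C(C)(C)C)c2cc(O[Si](C(C)C)(C(C)C)C(C)C)cc(C)c2O1 | intermediate
22 | (2S,4R)-4-(tert-butyldimethylsilyloxy)-2,8-dimethyl-6-(triisopropylsilyloxy)-2-[(3E,7E)-4,8,12-trimethyltrideca-3,7,11-trien-1-yl]chroman | CC(C)=CCC/C(C)=C/CC/C(C)=C/CC[C@@]1(C)C[C@@H](O[Si](C)(C)C(C)(C)C)c2cc(O[Si](C(C)C)(C(C)C)C(C)C)cc(C)c2O1 | intermediate
23 | (2S,4R)-2,8-dimethyl-6-(triisopropylsilyloxy)-2-[(3E,7E)-4,8,12-trimethyltrideca-3,7,11-trien-1-yl]chroman-4-ol | CC(C)=CCC/C(C)=C/CC/C(C)=C/CC[C@@]1(C)C[C@@H](O)c2cc(O[Si](C(C)C)(C(C)C)C(C)C)cc(C)c2O1 | intermediate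
24 | (2S,4R)-2,8-dimethyl-6-(triisopropylsilyloxy)-2-[(3E,7E)-4,8,12-trimethyltrideca-3,7,11-trien-1-yl]chroman-4-yl methanesulfonate | CC(C)=CCC/C(C)=C/CC/C(C)=C/CC[C@@]1(C)C[C@@H](OS(C)(=O)=O)c2cc(O[Si](C(C)C)(C(C)C)C(C)C)cc(C)c2O1 | intermediate
25 | triisopropyl({(2S)-2,8-dimethyl-2-[(3E,7E)-4,8,12-trimethyltrideca-3,7,11-trien-1-yl]-2H-chromen-6-yl}oxy)silane | CC(C)=CCC/C(C)=C/CC/C(C)=C/CC[C@@]1(C)C=Cc2cc(O[Si](C(C)C)(C(C)C)C(C)C)cc(C)c2O1 | intermediate
26 | (2S)-2,8-dimethyl-2-[(3E,7E)-4,8,12-trimethyltrideca-3,7,11-trien-1-yl]-2H-chromen-6-ol | CC(C)=CCC/C(C)=C/CC/C(C)=C/CC[C@@]1(C)C=Cc2cc(O)cc(C)c2O1 | target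

## Step count and weak points
Total steps: 15. Longest linear sequence: 11 (steps 1–7 and 12–15). The side branch takes 4 steps (8–11).

**Step 3 (domino vinylogous aldol/oxa-Michael).**
- Risks: prenal self-condensation, the competing oxa-Michael/aldol condensation to an achiral 2,2-dimethylchromene-3-carbaldehyde, or insufficient enantioselectivity.
- The fallback sets out from 4 and returns at 9. It sets C4 first by Lewis acid catalysis and relays it to C2.
- Compound 4 is acetylated (Ac2O, pyridine) to 2-formyl-6-methyl-4-(triisopropylsilyloxy)phenyl acetate F1.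
- Methyl 3-methylbut-2-enoate is converted (LDA, TBSCl, THF, −78 °C) into the silyl dienolate tert-butyl[(1-methoxy-3-methylbuta-1,3-dien-1-yl)oxy]dimethylsilane F2.
- F1 and F2 are joined in a catalytic enantioselective vinylogous Mukaiyama aldol addition (SiCl4, chiral binaphthyldiamine-derived bisphosphoramide, i-Pr2NEt, CH2Cl2, −78 °C), with the catalyst antipode chosen to give the 5R alcohol. The product is methyl (2E,5R)-5-[2-acetoxy-3-methyl-5-(triisopropylsilyloxy)phenyl]-5-hydroxy-3-methylpent-2-enoate F3.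
- Brief K2CO3/MeOH at 0 °C frees the phenol methyl (2E,5R)-5-hydroxy-5-[2-hydroxy-3-methyl-5-(triisopropylsilyloxy)phenyl]-3-methylpent-2-enoate F4.
- DBU in toluene at 60 °C brings about reversible oxa-Michael addition to methyl 2-[(2R,4R)-4-hydroxy-2,8-dimethyl-6-(triisopropylsilyloxy)chroman-2-yl]acetate F5. Only this cis isomer can lactonise, to the bridged tricyclic lactone F6, so the C4 centre dictates C2.
- LiBH4 in THF reduces F6 to diol 9.

**Step 12 (zinc insertion and Negishi coupling).**
- Risks: sluggish zinc insertion, protodemetalation or homocoupling.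
- The fallback sets out from 20 and 12 and returns at 22. It reverses the polarity and needs no palladium.
- Compound 20 is treated with t-BuLi (2 equiv, Et2O, −78 °C) to give [(1E,5E)-2,6,10-trimethylundeca-1,5,9-trien-1-yl]lithium F7.
- MgBr2·OEt2 converts F7 into [(1E,5E)-2,6,10-trimethylundeca-1,5,9-trien-1-yl]magnesium bromide F8.
- F8 displaces the iodide of 12 in a Li2CuCl4-catalysed substitution (THF/NMP, 0 °C) with retention of the alkene geometry, giving 22.

**Step 13 (selective removal of the benzylic TBS ether beside the aryl TIPS ether).**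
- Risks: partial loss of the TIPS group or premature ionisation at C4.
- The fallback sets out from 22 and returns at 26. It gives up the selectivity.
- Excess TBAF in THF removes both silyl groups to give (2S,4R)-2,8-dimethyl-2-[(3E,7E)-4,8,12-trimethyltrideca-3,7,11-trien-1-yl]chroman-4,6-diol F9.
- The activated benzylic alcohol of F9 is then lost in an acid-catalysed E1 dehydration (PPTS cat., toluene, 60 °C, dark). This gives 26 directly, without passing through 23–25.

## Further compounds
F1 | step 3 | 2-formyl-6-methyl-4-(triisopropylsilyloxy)phenyl acetate | CC(=O)Oc1c(C)cc(O[Si](C(C)C)(C(C)C)C(C)C)cc1C=O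
F2 | step 3 | tert-butyl[(1-methoxy-3-methylbuta-1,3-dien-1-yl)oxy]dimethylsilane | C=C(C)C=C(OC)O[Si](C)(C)C(C)(C)C
F3 | step 3 | methyl (2E,5R)-5-[2-acetoxy-3-methyl-5-(triisopropylsilyloxy)phenyl]-5-hydroxy-3-methylpent-2-enoate | COC(=O)/C=C(\C)C[C@@H](O)c1cc(O[Si](C(C)C)(C(C)C)C(C)C)cc(C)c1OC(C)=O
F4 | step 3 | methyl (2E,5R)-5-hydroxy-5-[2-hydroxy-3-methyl-5-(triisopropylsilyloxy)phenyl]-3-methylpent-2-enoate | COC(=O)/C=C(\C)C[C@@H](O)c1cc(O[Si](C(C)C)(C(C)C)C(C)C)cc(C)c1O
F5 | step 3 | methyl 2-[(2R,4R)-4-hydroxy-2,8-dimethyl-6-(triisopropylsilyloxy)chroman-2-yl]acetate | COC(=O)C[C@@]1(C)C[C@@H](O)c2cc(O[Si](C(C)C)(C(C)C)C(C)C)cc(C)c2O1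
F6 | step 3 | bridged tricyclic lactone (lactone of F5 between the C4 oxygen and the ester carbon) | O=C1C[C@@]2(C)C[C@@H](O1)c3cc(O[Si](C(C)C)(C(C)C)C(C)C)cc(C)c3O2
F7 | step 12 | [(1E,5E)-2,6,10-trimethylundeca-1,5,9-trien-1-yl]lithium | CC(C)=CCC/C(C)=C/CC/C(C)=C/[Li]
F8 | step 12 | [(1E,5E)-2,6,10-trimethylundeca-1,5,9-trien-1-yl]magnesium bromide | CC(C)=CCC/C(C)=C/CC/C(C)=C/[Mg]Br
F9 | step 13 | (2S,4R)-2,8-dimethyl-2-[(3E,7E)-4,8,12-trimethyltrideca-3,7,11-trien-1-yl]chroman-4,6-diol | CC(C)=CCC/C(C)=C/CC/C(C)=C/CC[C@@]1(C)C[C@@H](O)c2cc(O)cc(C)c2O1
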